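Clerodane numbering is used: ring A is C1–C5/C10, ring B is C5–C10. Ring B is treated as a masked cyclohexane-1,3-dione (C7, C9) and is closed by a tethered Michael–Claisen annulation. A malonate ester hung on the C3 oxygen of (R)-4-acetyl-3-methylcyclohex-3-enol adds to C5 (new C5–C6 bond, quaternary C5, bridged lactone); the acetyl enolate then opens that lactone (new C7–C8 bond). The step exploits the 1,3-diaxial relation of O3 and C6 across ring A and the C7/C9 dioxygen pattern of ring B: one enzyme-set carbinol fixes C5 and the cis ring fusion, then relays C9, C8 and C7, and finally becomes the C3 ketone.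

Key step: step 4

Remark: C17, C18, C19 and C20 are the carbons on C8, C4, C5 and C9, and C11–C16 is the side chain. The SMILES is read as the cis-fused clerodane with H-10, C19, C11 and the C7 acetoxy group on one face (called α) and C17 and C20 on the other (β); the C3 oxygen of the intermediates is β.

Step 1
Reactants: 1 2-(trimethylsilyloxy)buta-1,3-diene; 2 pent-3-yn-2-one
Product: 4 4-acetyl-3-methylcyclohex-3-en-1-one, via silyl enol ether 3 (not isolated)
Conditions: PhMe, 120 °C, sealed tube, Ar; then oxalic acid, THF/H2O, 0 °C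
Reagents that add atoms: none
Why: Thermal Diels–Alder reaction in which the nucleophilic C1 terminus of the 2-siloxydiene bonds to the β-carbon of the ynone, so that the oxygen-bearing carbon (future C3) and the acetyl-bearing carbon (future C10) end up 1,4 to each other, and buffered hydrolysis of the silyl enol ether should keep the double bond between C5 and C10.

Step 2
Reactants: 4 4-acetyl-3-methylcyclohex-3-en-1-one
Product: 5 (R)-4-acetyl-3-methylcyclohex-3-en-1-ol
Conditions: ketoreductase (R-selective KRED), NADP+ (cat.), i-PrOH, phosphate buffer pH 7, 30 °C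
Reagents that add atoms: none
Why: Enzymatic carbonyl reduction with isopropanol-driven cofactor recycling, in which the enzyme pocket tells the two CH2 flanks of the ring ketone apart through the remote alkene (no small hydride reagent can do this) and leaves the hindered conjugated acetyl group alone; this is the only stereocentre set by catalysis.

Step 3
Reactants: 5 (R)-4-acetyl-3-methylcyclohex-3-en-1-ol; 6 3-(tert-butoxy)-3-oxopropanoic acid
Product: 7 tert-butyl (R)-4-acetyl-3-methylcyclohex-3-en-1-yl malonate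
Conditions: DCC, DMAP (cat.), CH2Cl2, 0 → 25 °C
Reagents that add atoms: none
Why: Steglich esterification of the secondary alcohol with the malonic half ester under neutral conditions that do not move the double bond.

Step 4
Reactants: 7 tert-butyl (R)-4-acetyl-3-methylcyclohex-3-en-1-yl malonate
Product: 9 A/B-cis tert-butyl 3β-hydroxy-5-methyl-7,9-dioxodecalin-6-carboxylate, via bridged lactone 8 (not isolated)
Conditions: KOt-Bu (0.1 equiv), t-BuOH/THF, 25 °C; then KOt-Bu (2.5 equiv), 50 °C; aq. HCl work-up
Reagents that add atoms: none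
Why: Catalytic tert-butoxide forms the malonate anion, whose carbon (C6) adds in a 6-exo-trig intramolecular Michael reaction to C5, the β-carbon of the acetylcyclohexene, giving the bridged δ-lactone 8 (a 2-oxabicyclo[3.3.1]nonan-3-one); with excess base the methyl ketone enolate (C8) then attacks the lactone carbonyl C7 in a 6-exo-trig Claisen (Dieckmann-type) acyl transfer that closes ring B and expels the C3 alkoxide, the sequence being pulled forward by the stabilised 1,3-dione enolate. The closest known reaction type is the Michael–Claisen annulation of enones with malonates (as in the classical dimedone synthesis) combined with the acylation of ketone enolates by lactones. C5 is set by the tether: C6 can only reach C5 on the ring A face that carries O3, so the (R)-carbinol dictates the quaternary centre. C10 is set in the second closure: while C6 is held axial by the lactone bridge, only the C10 epimer with the acetyl group gauche to C6 (freely equilibrating next to the ketone) can reach C7, which gives the cis ring fusion (H-10 cis to C19). The step needs the malonate to add before the γ-position C4 is deprotonated (which would eject the ester), secured by using catalytic base until the Michael stage is complete, and it needs acyl transfer at the lactone rather than at the external ester, secured by the bulk of the tert-butyl group. C6 forms as an epimer mixture that disappears on decarboxylation in step 5.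

Step 5
Reactants: 9 A/B-cis tert-butyl 3β-hydroxy-5-methyl-7,9-dioxodecalin-6-carboxylate
Product: 12 A/B-cis 3β-hydroxy-7-methoxy-5-methyl-Δ7-octalin-9-one, via keto acid 10 (not isolated), via dione 11 (not isolated)
Conditions: TFA, CH2Cl2, 25 → 40 °C; concentrate; MeOH, HC(OMe)3, TsOH (cat.), 25 °C
Reagents that add atoms: methanol (CO)
Why: Acidolysis of the tert-butyl ester and decarboxylation of the β-keto acid give the 1,3-dione, and acid-catalysed enol etherification should place the methoxy group on C7, the carbonyl remote from the ring-fusion carbon C10, as is usual for 4-substituted cyclohexane-1,3-diones, while the mild acid should leave C10 unchanged.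

Step 6
Reactants: 12 A/B-cis 3β-hydroxy-7-methoxy-5-methyl-Δ7-octalin-9-one
Product: 13 A/B-cis 3β-(tert-butyldimethylsilyloxy)-7-methoxy-5-methyl-Δ7-octalin-9-one
Conditions: TBSCl, imidazole, DMF, 25 °C
Reagents that add atoms: tert-butyldimethylsilyl chloride (CC(C)(C)[Si](C)(C)Cl)
Why: Standard silylation of the unhindered C3 alcohol so that it can later be told apart from the C7 alcohol; the bulky equatorial silyloxy group also biases the cis-decalin towards the conformer used in steps 8 and 9.

Step 7
Reactants: 13 A/B-cis 3β-(tert-butyldimethylsilyloxy)-7-methoxy-5-methyl-Δ7-octalin-9-one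
Product: 15 A/B-cis 3β-(tert-butyldimethylsilyloxy)-5,9-dimethyl-Δ8-octalin-7-one, via carbinol 14 (not isolated)
Conditions: MeLi, CeCl3, THF, −78 °C; then 1 M HCl, THF, 0 °C
Reagents that add atoms: methyllithium ([Li]C)
Why: Stork–Danheiser sequence in which the organocerium reagent adds 1,2 to the C9 carbonyl without enolising C10, and acid hydrolysis of the enol ether with loss of water transposes the enone, putting the C20 methyl on C9 and the carbonyl on C7.

Step 8
Reactants: 15 A/B-cis 3β-(tert-butyldimethylsilyloxy)-5,9-dimethyl-Δ8-octalin-7-one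
Product: 19 A/B-cis 3β-(tert-butyldimethylsilyloxy)-5,9β-dimethyl-8-methylene-9α-vinyldecalin-7-one, via silyl enol ether 16 (not isolated), via Mannich base 17 (not isolated), via ammonium iodide 18 (not isolated)
Conditions: CH2=CHMgBr, CuBr·SMe2 (20 mol %), TMSCl, THF, −78 → −40 °C; concentrate; CH2=NMe2+ I−, CH2Cl2, 25 °C; MeI; then aq. NaHCO3
Reagents that add atoms: vinylmagnesium bromide (C=C[Mg]Br); dimethylmethyleneammonium iodide (C=[N+](C)C.[I-])
Why: Copper-catalysed conjugate addition of the vinyl Grignard reagent with silyl trapping should create the C9 quaternary centre by attack on the convex face of the cis-fused bicycle (the face of H-10 and C19, anti to the C10–C1 bond), and the regiodefined silyl enol ether is then aminomethylated at C8 (Mannich reaction) and eliminated through the methiodide to the exocyclic enone.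

Step 9
Reactants: 19 A/B-cis 3β-(tert-butyldimethylsilyloxy)-5,9β-dimethyl-8-methylene-9α-vinyldecalin-7-one
Product: 21 A/B-cis 3β-(tert-butyldimethylsilyloxy)-5,8β,9β-trimethyl-9α-vinyldecalin-7α-ol, via saturated ketone 20 (not isolated)
Conditions: Li, NH3 (liq.), EtOH, THF, −78 → −33 °C (inverse addition); NH4Cl
Reagents that add atoms: none
Why: Dissolving-metal reduction in which the enone is reduced to its enolate, protonation at C8 on the α face (anti to the axial C20 methyl) should make C17 equatorial and β, and the ketone is then reduced under thermodynamic control to the equatorial 7α-alcohol, which a hydride reagent blocked on the β face by C20 and C4 would not give.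

Step 10
Reactants: 21 A/B-cis 3β-(tert-butyldimethylsilyloxy)-5,8β,9β-trimethyl-9α-vinyldecalin-7α-ol
Product: 22 A/B-cis 7α-acetoxy-3β-(tert-butyldimethylsilyloxy)-5,8β,9β-trimethyl-9α-vinyldecalin
Conditions: Ac2O, DMAP, pyridine, 25 °C
Reagents that add atoms: acetic anhydride (CC(=O)OC(C)=O)
Why: DMAP-catalysed acetylation of the hindered secondary alcohol with retention at C7.

Step 11
Reactants: 23 tert-butyl 3-oxobutanoate
Product: 24 tert-butyl (E)-3-(trifluoromethylsulfonyloxy)but-2-enoate
Conditions: Tf2O, aq. Me4NOH, hexane, 5 °C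
Reagents that add atoms: trifluoromethanesulfonic anhydride (O=S(=O)(OS(=O)(=O)C(F)(F)F)C(F)(F)F)
Why: O-Triflation of the non-chelated ammonium enolate of the β-keto ester under biphasic conditions should give the E enol triflate (triflate trans to the ester) needed for the E side chain.

Step 12
Reactants: 22 A/B-cis 7α-acetoxy-3β-(tert-butyldimethylsilyloxy)-5,8β,9β-trimethyl-9α-vinyldecalin; 24 tert-butyl (E)-3-(trifluoromethylsulfonyloxy)but-2-enoate
Product: 26 tert-butyl ester of 7α-acetoxy-3β-(tert-butyldimethylsilyloxy)-cis-clerod-13E-en-15-oic acid, via alkylborane 25 (not isolated)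
Conditions: 9-BBN, THF, 50 °C; then 24, Pd(dppf)Cl2 (5 mol %), K3PO4 (aq), DMF, 25 °C
Reagents that add atoms: none
Why: Anti-Markovnikov hydroboration of the terminal vinyl group and B-alkyl Suzuki–Miyaura coupling with the enol triflate, which proceeds with retention of the alkene geometry and tolerates the acetate, the silyl ether and the tert-butyl ester.

Step 13
Reactants: 26 tert-butyl ester of 7α-acetoxy-3β-(tert-butyldimethylsilyloxy)-cis-clerod-13E-en-15-oic acid
Product: 27 tert-butyl ester of 7α-acetoxy-3β-hydroxy-cis-clerod-13E-en-15-oic acid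
Conditions: HF·pyridine, THF/pyridine, 0 → 25 °C
Reagents that add atoms: none
Why: Fluoride-mediated cleavage of the secondary silyl ether under buffered non-basic conditions that leave the acetate and the tert-butyl ester in place.

Step 14
Reactants: 27 tert-butyl ester of 7α-acetoxy-3β-hydroxy-cis-clerod-13E-en-15-oic acid
Product: 28 tert-butyl ester of 7α-acetoxy-3-oxo-cis-clerod-13E-en-15-oic acid
Conditions: DMP, CH2Cl2, 25 °C
Reagents that add atoms: none
Why: Neutral oxidation of the secondary alcohol with the hypervalent iodine reagent gives the C3 ketone and erases the relay stereocentre.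

Step 15
Reactants: 28 tert-butyl ester of 7α-acetoxy-3-oxo-cis-clerod-13E-en-15-oic acid
Product: 31 tert-butyl ester of 7α-acetoxy-2-(tert-butyldimethylsilyloxy)-3-oxo-cis-clerod-13E-en-15-oic acid, via silyl enol ether 29 (not isolated), via silyloxy epoxide 30 (not isolated)
Conditions: LiN(SiMe3)2, THF, −78 °C; TBSOTf; then dimethyldioxirane, acetone/CH2Cl2, −40 → 0 °C
Reagents that add atoms: tert-butyldimethylsilyl triflate (CC(C)(C)[Si](C)(C)OS(=O)(=O)C(F)(F)F); dimethyldioxirane (CC1(C)OO1)
Why: Rubottom oxidation in which kinetic deprotonation occurs at C2 because C4 is neopentyl (next to quaternary C5), and epoxidation of the electron-rich silyl enol ether followed by silyl migration gives the 2-silyloxy ketone, whose C2 configuration is irrelevant because C2 becomes sp2.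

Step 16
Reactants: 31 tert-butyl ester of 7α-acetoxy-2-(tert-butyldimethylsilyloxy)-3-oxo-cis-clerod-13E-en-15-oic acid
Product: 34 tert-butyl ester of 7α-acetoxy-2-(tert-butyldimethylsilyloxy)-3-oxo-cis-cleroda-4(18),13E-dien-15-oic acid, via Mannich base 32 (not isolated), via ammonium iodide 33 (not isolated)
Conditions: LiN(SiMe3)2, THF, −78 °C; CH2=NMe2+ I−, −78 → 25 °C; MeI; then aq. NaHCO3
Reagents that add atoms: dimethylmethyleneammonium iodide (C=[N+](C)C.[I-])
Why: With C2 blocked by the silyloxy group the amide base should enolise the ketone only towards C4 (it is too weak to deprotonate the acetate), and aminomethylation (Mannich reaction), quaternisation and base-induced β-elimination install the C18 exocyclic methylene.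

Step 17
Reactants: 34 tert-butyl ester of 7α-acetoxy-2-(tert-butyldimethylsilyloxy)-3-oxo-cis-cleroda-4(18),13E-dien-15-oic acid
Product: 35 7α-acetoxy-2-hydroxy-3-oxo-cis-cleroda-4(18),13E-dien-15-oic acid
Conditions: TFA/H2O (9:1), CH2Cl2, 0 → 25 °C
Reagents that add atoms: none
Why: Acidolysis removes the tert-butyl ester (as isobutene) and the silyl ether in one operation without touching the secondary acetate.

Step 18
Reactants: 35 7α-acetoxy-2-hydroxy-3-oxo-cis-cleroda-4(18),13E-dien-15-oic acid
Product: 36 7α-acetoxy-2-hydroxy-3-oxo-cis-cleroda-1,4(18),13E-trien-15-oic acid (CNP0192653.1)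
Conditions: DMP, CH2Cl2, 25 °C
Reagents that add atoms: none
Why: Oxidation of the acyloin gives the 2,3-diketone, which can enolise only towards C1 and should therefore exist as the diosphenol of the target.

Compound list
1 | 2-(trimethylsilyloxy)buta-1,3-diene | C=CC(=C)O[Si](C)(C)C | starting material
2 | pent-3-yn-2-one | CC#CC(C)=O | starting material
3 | 1-[2-methyl-4-(trimethylsilyloxy)cyclohexa-1,4-dien-1-yl]ethan-1-one | C1C(O[Si](C)(C)C)=CCC(C(C)=O)=C1C | intermediate
4 | 4-acetyl-3-methylcyclohex-3-en-1-one | C1C(=O)CCC(C(C)=O)=C1C | intermediate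
5 | (R)-4-acetyl-3-methylcyclohex-3-en-1-ol | C1[C@H](O)CCC(C(C)=O)=C1C | intermediate
6 | 3-(tert-butoxy)-3-oxopropanoic acid | OC(=O)CC(=O)OC(C)(C)C | starting material
7 | tert-butyl (R)-4-acetyl-3-methylcyclohex-3-en-1-yl malonate | C1[C@H](OC(=O)CC(=O)OC(C)(C)C)CCC(C(C)=O)=C1C | intermediate
8 | tert-butyl 6-acetyl-5-methyl-3-oxo-2-oxabicyclo[3.3.1]nonane-4-carboxylate (bridgeheads fixed by the tether; positions 4 and 6 epimer mixtures) | C1[C@H]2CCC(C(C)=O)[C@]1(C)C(C(=O)OC(C)(C)C)C(=O)O2 | intermediate
9 | A/B-cis tert-butyl 3β-hydroxy-5-methyl-7,9-dioxodecalin-6-carboxylate (C6 epimers, enol tautomers) | C1[C@H](O)CC[C@@H]2C(=O)CC(=O)C(C(=O)OC(C)(C)C)[C@]12C | intermediate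
10 | A/B-cis 3β-hydroxy-5-methyl-7,9-dioxodecalin-6-carboxylic acid | C1[C@H](O)CC[C@@H]2C(=O)CC(=O)C(C(=O)O)[C@]12C | intermediate
11 | A/B-cis 3β-hydroxy-5-methyldecalin-7,9-dione | C1[C@H](O)CC[C@@H]2C(=O)CC(=O)C[C@]12C | intermediate
12 | A/B-cis 3β-hydroxy-7-methoxy-5-methyl-Δ7-octalin-9-one | C1[C@H](O)CC[C@@H]2C(=O)C=C(OC)C[C@]12C | intermediate
13 | A/B-cis 3β-(tert-butyldimethylsilyloxy)-7-methoxy-5-methyl-Δ7-octalin-9-one | C1[C@H](O[Si](C)(C)C(C)(C)C)CC[C@@H]2C(=O)C=C(OC)C[C@]12C | intermediate
14 | A/B-cis 3β-(tert-butyldimethylsilyloxy)-7-methoxy-5,9-dimethyl-Δ7-octalin-9-ol (C9 epimers) | C1[C@H](O[Si](C)(C)C(C)(C)C)CC[C@@H]2C(C)(O)C=C(OC)C[C@]12C | intermediate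
15 | A/B-cis 3β-(tert-butyldimethylsilyloxy)-5,9-dimethyl-Δ8-octalin-7-one | C1[C@H](O[Si](C)(C)C(C)(C)C)CC[C@@H]2C(C)=CC(=O)C[C@]12C | intermediate
16 | 7-trimethylsilyl enol ether of the 9α-vinyl-9β-methyl adduct | C1[C@H](O[Si](C)(C)C(C)(C)C)CC[C@@H]2[C@@](C)(C=C)C=C(O[Si](C)(C)C)C[C@]12C | intermediate
17 | 8-(dimethylaminomethyl) ketone (C8 epimers) | C1[C@H](O[Si](C)(C)C(C)(C)C)CC[C@@H]2[C@@](C)(C=C)C(CN(C)C)C(=O)C[C@]12C | intermediate
18 | 8-(trimethylammoniomethyl) ketone iodide | C1[C@H](O[Si](C)(C)C(C)(C)C)CC[C@@H]2[C@@](C)(C=C)C(C[N+](C)(C)C)C(=O)C[C@]12C.[I-] | intermediate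
19 | A/B-cis 3β-(tert-butyldimethylsilyloxy)-5,9β-dimethyl-8-methylene-9α-vinyldecalin-7-one | C1[C@H](O[Si](C)(C)C(C)(C)C)CC[C@@H]2[C@@](C)(C=C)C(=C)C(=O)C[C@]12C | intermediate
20 | A/B-cis 3β-(tert-butyldimethylsilyloxy)-5,8β,9β-trimethyl-9α-vinyldecalin-7-one | C1[C@H](O[Si](C)(C)C(C)(C)C)CC[C@@H]2[C@@](C)(C=C)[C@H](C)C(=O)C[C@]12C | intermediate
21 | A/B-cis 3β-(tert-butyldimethylsilyloxy)-5,8β,9β-trimethyl-9α-vinyldecalin-7α-ol | C1[C@H](O[Si](C)(C)C(C)(C)C)CC[C@@H]2[C@@](C)(C=C)[C@H](C)[C@@H](O)C[C@]12C | intermediate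
22 | A/B-cis 7α-acetoxy-3β-(tert-butyldimethylsilyloxy)-5,8β,9β-trimethyl-9α-vinyldecalin | C1[C@H](O[Si](C)(C)C(C)(C)C)CC[C@@H]2[C@@](C)(C=C)[C@H](C)[C@@H](OC(C)=O)C[C@]12C | intermediate
23 | tert-butyl 3-oxobutanoate | CC(=O)CC(=O)OC(C)(C)C | starting material
24 | tert-butyl (E)-3-(trifluoromethylsulfonyloxy)but-2-enoate | C/C(OS(=O)(=O)C(F)(F)F)=C\C(=O)OC(C)(C)C | intermediate
25 | B-alkyl-9-BBN adduct of 22 (boron on C12) | C1[C@H](O[Si](C)(C)C(C)(C)C)CC[C@@H]2[C@@](C)(CCB3C4CCCC3CCC4)[C@H](C)[C@@H](OC(C)=O)C[C@]12C | intermediate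
26 | tert-butyl ester of 7α-acetoxy-3β-(tert-butyldimethylsilyloxy)-cis-clerod-13E-en-15-oic acid | C1[C@H](O[Si](C)(C)C(C)(C)C)CC[C@@H]2[C@@](C)(CC/C(C)=C/C(=O)OC(C)(C)C)[C@H](C)[C@@H](OC(C)=O)C[C@]12C | intermediate
27 | tert-butyl ester of 7α-acetoxy-3β-hydroxy-cis-clerod-13E-en-15-oic acid | C1[C@H](O)CC[C@@H]2[C@@](C)(CC/C(C)=C/C(=O)OC(C)(C)C)[C@H](C)[C@@H](OC(C)=O)C[C@]12C | intermediate
28 | tert-butyl ester of 7α-acetoxy-3-oxo-cis-clerod-13E-en-15-oic acid | C1C(=O)CC[C@@H]2[C@@](C)(CC/C(C)=C/C(=O)OC(C)(C)C)[C@H](C)[C@@H](OC(C)=O)C[C@]12C | intermediate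
29 | 3-(tert-butyldimethylsilyl) Δ2 enol ether of 28 | C1C(O[Si](C)(C)C(C)(C)C)=CC[C@@H]2[C@@](C)(CC/C(C)=C/C(=O)OC(C)(C)C)[C@H](C)[C@@H](OC(C)=O)C[C@]12C | intermediate
30 | 2,3-epoxide of 29 (epoxide face undefined) | C1C3(O[Si](C)(C)C(C)(C)C)OC3C[C@@H]2[C@@](C)(CC/C(C)=C/C(=O)OC(C)(C)C)[C@H](C)[C@@H](OC(C)=O)C[C@]12C | intermediate
31 | tert-butyl ester of 7α-acetoxy-2-(tert-butyldimethylsilyloxy)-3-oxo-cis-clerod-13E-en-15-oic acid (C2 epimers) | C1C(=O)C(O[Si](C)(C)C(C)(C)C)C[C@@H]2[C@@](C)(CC/C(C)=C/C(=O)OC(C)(C)C)[C@H](C)[C@@H](OC(C)=O)C[C@]12C | intermediate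
32 | 4-(dimethylaminomethyl) derivative of 31 (C4 epimers) | C1(CN(C)C)C(=O)C(O[Si](C)(C)C(C)(C)C)C[C@@H]2[C@@](C)(CC/C(C)=C/C(=O)OC(C)(C)C)[C@H](C)[C@@H](OC(C)=O)C[C@]12C | intermediate
33 | 4-(trimethylammoniomethyl) derivative of 31, iodide | C1(C[N+](C)(C)C)C(=O)C(O[Si](C)(C)C(C)(C)C)C[C@@H]2[C@@](C)(CC/C(C)=C/C(=O)OC(C)(C)C)[C@H](C)[C@@H](OC(C)=O)C[C@]12C.[I-] | intermediate
34 | tert-butyl ester of 7α-acetoxy-2-(tert-butyldimethylsilyloxy)-3-oxo-cis-cleroda-4(18),13E-dien-15-oic acid | C=C1C(=O)C(O[Si](C)(C)C(C)(C)C)C[C@@H]2[C@@](C)(CC/C(C)=C/C(=O)OC(C)(C)C)[C@H](C)[C@@H](OC(C)=O)C[C@]12C | intermediate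
35 | 7α-acetoxy-2-hydroxy-3-oxo-cis-cleroda-4(18),13E-dien-15-oic acid (C2 epimers) | C=C1C(=O)C(O)C[C@@H]2[C@@](C)(CC/C(C)=C/C(=O)O)[C@H](C)[C@@H](OC(C)=O)C[C@]12C | intermediate
36 | 7α-acetoxy-2-hydroxy-3-oxo-cis-cleroda-1,4(18),13E-trien-15-oic acid (CNP0192653.1) | C=C1C(=O)C(O)=C[C@@H]2[C@@](C)(CC/C(C)=C/C(=O)O)[C@H](C)[C@@H](OC(C)=O)C[C@]12C | target

Total step count: 18. Longest linear sequence: 17 steps (steps 1–10 and 12–18); step 11 prepares the coupling partner.

Steps most likely to fail

1. Step 4 (key step). The Michael addition to the fully substituted C5 may be slow or reversible, so that base-induced ejection of the malonate through the γ-anion at C4 overtakes it, or the ketone enolate may fail to open the bridged lactone. Fallback (radical formation of the C5–C6 bond, then a separate Claisen closure), setting out from alcohol 5: ethyl vinyl ether and NBS (CH2Cl2, −40 °C) should give the bromoacetal F1; Bu3SnH/AIBN (PhH, 80 °C, slow addition) should effect a 6-exo Ueno–Stork radical cyclisation onto C5 to give the bridged cyclic acetal F2, with C6 again forced onto the face of O3; Jones oxidation (CrO3, H2SO4, acetone, 0 °C) should give the bridged lactone F3; KOt-Bu (t-BuOH/THF, 50 °C) should then close ring B by the same lactone-opening Claisen condensation and give dione 11, where the route is rejoined at the second stage of step 5.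

2. Step 8. The conjugate addition may suffer from poor facial selectivity (delivery of the carbon nucleophile to the concave face) or from sluggish attack at the hindered β-carbon. Fallback (the two C9 substituents are introduced in the reverse order, so that a cuprate entering on the concave face now delivers the C20 methyl), setting out from vinylogous ester 13: the Grignard reagent of 2-(2-bromoethyl)-2-methyl-1,3-dioxolane with CeCl3 (THF, −78 °C) followed by oxalic acid work-up should give the chain-bearing enone F4; Me2CuLi/TMSCl (THF, −78 °C), then MeI/HMPA and equilibration with NaOMe/MeOH should give the 8β,9β-dimethyl ketone F5; Li/NH3/EtOH should give the 7α-alcohol F6; Ac2O/DMAP should give the acetate F7; PPTS in acetone/H2O should unmask the methyl ketone F8; a Horner–Wadsworth–Emmons reaction with tert-butyl diethylphosphonoacetate and NaH (THF), with separation of the minor Z isomer, should give ester 26, where the route is rejoined.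

3. Step 2. The β,γ-unsaturated ketone may isomerise into conjugation before it is reduced, or the enzyme may discriminate the two CH2 flanks poorly and give low enantioselectivity. Fallback (classical resolution in place of asymmetric reduction), setting out from ketone 4: NaBH4 (EtOH, −78 °C), which should reduce the saturated ring ketone in preference to the conjugated acetyl group, gives the racemic alcohol F9; esterification with (S)-O-acetylmandelic acid (DCC, DMAP) and separation of the diastereomers by chromatography or crystallisation gives the (R)-alcohol ester F10; K2CO3/MeOH then releases alcohol 5, where the route is rejoined.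

Further compounds
F1 | step 4 | 2-bromo-1-ethoxyethyl ether of (R)-4-acetyl-3-methylcyclohex-3-en-1-ol (acetal epimers) | C1[C@H](OC(CBr)OCC)CCC(C(C)=O)=C1C
F2 | step 4 | 6-acetyl-3-ethoxy-5-methyl-2-oxabicyclo[3.3.1]nonane (acetal and C6 epimers) | C1[C@H]2CCC(C(C)=O)[C@]1(C)CC(OCC)O2
F3 | step 4 | 6-acetyl-5-methyl-2-oxabicyclo[3.3.1]nonan-3-one (C6 epimers) | C1[C@H]2CCC(C(C)=O)[C@]1(C)CC(=O)O2
F4 | step 8 | A/B-cis 3β-(tert-butyldimethylsilyloxy)-5-methyl-9-[2-(2-methyl-1,3-dioxolan-2-yl)ethyl]-Δ8-octalin-7-one | C1[C@H](O[Si](C)(C)C(C)(C)C)CC[C@@H]2C(CCC3(C)OCCO3)=CC(=O)C[C@]12C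
F5 | step 8 | A/B-cis 3β-(tert-butyldimethylsilyloxy)-5,8β,9β-trimethyl-9α-[2-(2-methyl-1,3-dioxolan-2-yl)ethyl]decalin-7-one | C1[C@H](O[Si](C)(C)C(C)(C)C)CC[C@@H]2[C@@](C)(CCC3(C)OCCO3)[C@H](C)C(=O)C[C@]12C
F6 | step 8 | 7α-alcohol from F5 | C1[C@H](O[Si](C)(C)C(C)(C)C)CC[C@@H]2[C@@](C)(CCC3(C)OCCO3)[C@H](C)[C@@H](O)C[C@]12C
F7 | step 8 | 7α-acetate of F6 | C1[C@H](O[Si](C)(C)C(C)(C)C)CC[C@@H]2[C@@](C)(CCC3(C)OCCO3)[C@H](C)[C@@H](OC(C)=O)C[C@]12C
F8 | step 8 | A/B-cis 7α-acetoxy-3β-(tert-butyldimethylsilyloxy)-5,8β,9β-trimethyl-9α-(3-oxobutyl)decalin | C1[C@H](O[Si](C)(C)C(C)(C)C)CC[C@@H]2[C@@](C)(CCC(C)=O)[C@H](C)[C@@H](OC(C)=O)C[C@]12C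
F9 | step 2 | racemic 4-acetyl-3-methylcyclohex-3-en-1-ol | C1C(O)CCC(C(C)=O)=C1C
F10 | step 2 | (R)-4-acetyl-3-methylcyclohex-3-en-1-yl (S)-2-acetoxy-2-phenylacetate | C1[C@H](OC(=O)[C@@H](OC(C)=O)c2ccccc2)CCC(C(C)=O)=C1C
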